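## Retrosynthetic overview
1. The three esters go on last, one at a time, as each hydroxyl is unveiled. The C2 and C6 carbinols come from ketones by reduction directed by the C4 hydroxyl. The C10 oxygen comes from 1,6-borylation of a dienone, then SN2 inversion with benzoic acid.
2. The hydroxy dienone-dione core comes from a silylene-bridged cycloheptatriene by desilylation and ketonisation, which sets C5.
3. Key disconnection: C1–C5 and C1–C10 are cut together. This is an intramolecular Buchner reaction of an α-methyl-α-diazoketone on a 2-silyloxy-4-methylphenyl ring, with C1 set by C4.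
4. The diazoketone comes from an o-hydroxyaryl isopropyl ketone by phenol-directed asymmetric allylation (sets C4), Wacker oxidation, methylation and diazo transfer.
5. The ketone comes from m-cresol and isobutyryl chloride. Ring order: the benzene ring is bought, and it expands to the seven-membered ring in the same operation that closes the five-membered ring.

**Numbering used (daucane):**
- C1 is the angular carbon bearing CH3.
- C2–C3–C4 complete the five-membered ring. C4 bears OH and isopropyl.
- C5 is the ring-fusion CH.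
- C6–C10 complete the seven-membered ring. C8 bears CH3.
- β is the face of the C1 methyl.
- In the aromatic precursors the ring carbons are already called C5 (ipso), C6 (C–O), C8 (C–CH3) and C10 (free ortho CH).

**Assumption:** the (S,S)-allylsilane is taken to give the (R)-carbinol. If the facial sense is the opposite, the equally available (R,R)-reagent is used.

## Route

Step 1
Reactants: 1 m-cresol; 2 isobutyryl chloride
Product: 4 1-(2-hydroxy-4-methylphenyl)-2-methylpropan-1-one, via m-tolyl isobutyrate 3 (not isolated)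
Conditions: neat, 60 °C; then AlCl3 (1.5 equiv), 140 °C; aq HCl
Reagents that add atoms: none
Why: O-acylation followed by a high-temperature Fries rearrangement gives the chelated ortho-hydroxy ketone at the unhindered ortho position (para to CH3); no stereocentre is formed.

Step 2
Reactants: 4 1-(2-hydroxy-4-methylphenyl)-2-methylpropan-1-one; 5 (S,S)-2-allyl-1,3-bis(4-bromobenzyl)-2-chlorooctahydro-1H-benzo[d][1,3,2]diazasilole
Product: 6 (R)-2-(3-hydroxy-2-methylhex-5-en-3-yl)-5-methylphenol
Conditions: 5 (1.5 equiv), CH2Cl2, 23 °C, 48 h; 1 M HCl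
Reagents that add atoms: none
Why: In this Leighton asymmetric allylation the phenol displaces chloride on the strained chiral silane and the bound ketone is allylated through a closed chair transition state; this directed mode is known for hindered (isopropyl, tert-butyl) o-hydroxyaryl ketones and sets C4 as R.

Step 3
Reactants: 6 (R)-2-(3-hydroxy-2-methylhex-5-en-3-yl)-5-methylphenol
Product: 7 (R)-4-allyl-2,2-di-tert-butyl-4-isopropyl-7-methyl-4H-benzo[d][1,3,2]dioxasiline
Conditions: tBu2Si(OTf)2, 2,6-lutidine, CH2Cl2, 0 °C to rt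
Reagents that add atoms: di-tert-butylsilyl bis(trifluoromethanesulfonate), CC(C)(C)[Si](OS(=O)(=O)C(F)(F)F)(OS(=O)(=O)C(F)(F)F)C(C)(C)C
Why: Silylene acetal formation protects both oxygens in one step, makes O4 a poor ylide donor, and locks O4 in the arene plane beside C6 so that the allyl arm and the isopropyl group sit on opposite arene faces.

Step 4
Reactants: 7 (R)-4-allyl-2,2-di-tert-butyl-4-isopropyl-7-methyl-4H-benzo[d][1,3,2]dioxasiline
Product: 8 (R)-1-(2,2-di-tert-butyl-4-isopropyl-7-methyl-4H-benzo[d][1,3,2]dioxasilin-4-yl)propan-2-one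
Conditions: PdCl2 (10 mol %), CuCl, O2 (1 atm), DMF/H2O 7:1, rt
Reagents that add atoms: water, O
Why: Tsuji–Wacker oxidation of the terminal alkene gives the Markovnikov methyl ketone (C2=O), and the robust silylene and the arene are untouched.

Step 5
Reactants: 8 (R)-1-(2,2-di-tert-butyl-4-isopropyl-7-methyl-4H-benzo[d][1,3,2]dioxasilin-4-yl)propan-2-one
Product: 9 (R)-1-(2,2-di-tert-butyl-4-isopropyl-7-methyl-4H-benzo[d][1,3,2]dioxasilin-4-yl)butan-2-one
Conditions: LDA (1.05 equiv), THF, −78 °C; MeI, DMPU, −78 to −40 °C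
Reagents that add atoms: iodomethane, CI
Why: Kinetic enolate alkylation works because LDA removes a proton from the open CH3 side and not from the neopentyl C3H2, so no β-elimination of O4 can occur, and MeI supplies the future angular methyl carbon.

Step 6
Reactants: 9 (R)-1-(2,2-di-tert-butyl-4-isopropyl-7-methyl-4H-benzo[d][1,3,2]dioxasilin-4-yl)butan-2-one
Product: 11 (R)-3-diazo-1-(2,2-di-tert-butyl-4-isopropyl-7-methyl-4H-benzo[d][1,3,2]dioxasilin-4-yl)butan-2-one, via trifluoroacetyl ketone 10 (not isolated)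
Conditions: LiHMDS, THF, −78 °C; CF3CO2CH2CF3; aq HCl; then MsN3, Et3N, H2O, MeCN, rt
Reagents that add atoms: methanesulfonyl azide, CS(=O)(=O)N=[N+]=[N-]; 2,2,2-trifluoroethyl trifluoroacetate, O=C(OCC(F)(F)F)C(F)(F)F (its CF3CO group is carried only by 10)
Why: In the Danheiser detrifluoroacetylative diazo transfer, kinetic trifluoroacetylation occurs at the less hindered ethyl CH2 and activates exactly that carbon (C1) for diazo transfer.

Step 7
Reactants: 11 (R)-3-diazo-1-(2,2-di-tert-butyl-4-isopropyl-7-methyl-4H-benzo[d][1,3,2]dioxasilin-4-yl)butan-2-one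
Product: 13 2-oxodauca-5,7,9-triene-4β,6-diol 4,6-di-tert-butylsilylene ether (1β-CH3, 4α-isopropyl), via norcaradiene 12 (not isolated)
Conditions: Rh2(O2CCF3)4 (1 mol %), CH2Cl2, reflux, slow addition of 11
Reagents that add atoms: none
Why: This is an intramolecular Buchner reaction (arene cyclopropanation, then 6π norcaradiene-to-cycloheptatriene opening) in which the electrophilic carbene attacks the ipso carbon activated by the ortho silyloxy and para methyl groups and closes onto the free ortho carbon C10 because C6 is blocked, so both carbocycles form at once; the arm can reach only the arene face it sits on while O4 is held in plane beside C6, so C1 forms with CH3 cis to O4 and trans to isopropyl (as in the known trans selectivity of 3-substituted 8a-methylazulenones), and the perfluoroacylate ligand favours arene addition over C–H insertion.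

Step 8
Reactants: 13 2-oxodauca-5,7,9-triene-4β,6-diol 4,6-di-tert-butylsilylene ether
Product: 15 4β-hydroxydauca-7,9-diene-2,6-dione (1β-CH3, 5α-H), via trienol 14 (not isolated)
Conditions: HF·pyridine, pyridine, THF, 0 °C
Reagents that add atoms: none
Why: Buffered fluoride cleaves both Si–O bonds and the freed trienol ketonises by protonation at C5; the epimerisable C5 settles as 5α-H (trans fusion) because only then is C6=O cis to the 4β-OH (hydrogen bond) and away from the isopropyl group.

Step 9
Reactants: 15 4β-hydroxydauca-7,9-diene-2,6-dione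
Product: 16 4β-hydroxy-10α-(pinacolboryl)dauc-8-ene-2,6-dione
Conditions: CuCl (5 mol %), Xantphos, NaOtBu (10 mol %), B2pin2, MeOH (2 equiv), THF, −20 °C
Reagents that add atoms: bis(pinacolato)diboron, CC1(C)OB(OC1(C)C)B1OC(C)(C)C(C)(C)O1
Why: In this copper-catalysed 1,6-conjugate borylation the β-methyl group blocks 1,4-attack, so boryl copper adds to the δ-carbon C10 from the α face, anti to the axial C1 methyl, and kinetic α-protonation of the dienolate leaves C7H2 and the C8=C9 alkene.

Step 10
Reactants: 16 4β-hydroxy-10α-(pinacolboryl)dauc-8-ene-2,6-dione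
Product: 17 4β,6α-dihydroxy-10α-(pinacolboryl)dauc-8-en-2-one
Conditions: Me4NBH(OAc)3 (1.2 equiv), MeCN/AcOH 1:1, −35 °C
Reagents that add atoms: none
Why: In this Evans–Saksena reduction the 4β-OH binds boron and delivers hydride to the β face of C6=O through a chair transition state to give the 6α-alcohol (1,3-anti); the neopentyl ring ketone C2 would need a strained bridged transition state and is left, and no C10 hydroxyl is yet present to steer hydride to C2.

Step 11
Reactants: 17 4β,6α-dihydroxy-10α-(pinacolboryl)dauc-8-en-2-one; 18 angelic acid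
Product: 21 6α-angeloyloxy-4β,10α-dihydroxydauc-8-en-2-one, via mixed anhydride 19 (not isolated), via boronate angelate 20 (not isolated)
Conditions: 18, 2,4,6-Cl3C6H2COCl, Et3N, toluene, rt; add 17, 80 °C; then 30 % H2O2, NaHCO3, THF/H2O, 0 °C
Reagents that add atoms: hydrogen peroxide, OO
Why: A Yamaguchi-type mixed-anhydride esterification run without DMAP keeps the Z-alkene of the angelate and acylates the only secondary hydroxyl, and the stereoretentive oxidation of the allylic C–B bond then gives the 10α-alcohol.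

Step 12
Reactants: 21 6α-angeloyloxy-4β,10α-dihydroxydauc-8-en-2-one; 22 benzoic acid
Product: 23 6α-angeloyloxy-10β-benzoyloxy-4β-hydroxydauc-8-en-2-one
Conditions: PPh3, DIAD, toluene, 0 °C to rt
Reagents that add atoms: none
Why: In this Mitsunobu reaction SN2 displacement of the allylic oxyphosphonium by benzoate inverts C10 to 10β-OBz; C1 has no β-hydrogen for elimination, C6 is no longer a ketone so vinylogous elimination is shut off, and SN2' attack would have to hit the fully substituted C8.

Step 13
Reactants: 23 6α-angeloyloxy-10β-benzoyloxy-4β-hydroxydauc-8-en-2-one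
Product: 24 6α-angeloyloxy-10β-benzoyloxydauc-8-ene-2α,4β-diol
Conditions: Me4NBH(OAc)3 (5 equiv), MeCN/AcOH 1:1, 0 °C to rt
Reagents that add atoms: none
Why: In this second Evans–Saksena reduction the 4β-OH is now the only free hydroxyl and C2=O the only ketone, so hydride arrives on the β face and gives the 2α-alcohol (trans-1,3-diol) while the esters are inert.

Step 14
Reactants: 24 6α-angeloyloxy-10β-benzoyloxydauc-8-ene-2α,4β-diol
Product: 25 2α-acetoxy-6α-angeloyloxy-10β-benzoyloxydauc-8-en-4β-ol, (1R,2S,4R,5S,6S,10S), the target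
Conditions: Ac2O, pyridine, DMAP (cat.), CH2Cl2, rt
Reagents that add atoms: acetic anhydride, CC(=O)OC(C)=O
Why: This is a chemoselective acetylation of the only secondary hydroxyl, because the hindered tertiary 4β-OH does not react under these conditions.

## Compound list
1 | m-cresol | Cc1cccc(O)c1 | starting material
2 | isobutyryl chloride | CC(C)C(=O)Cl | starting material
3 | m-tolyl isobutyrate | CC(C)C(=O)Oc1cccc(C)c1 | intermediate
4 | 1-(2-hydroxy-4-methylphenyl)-2-methylpropan-1-one | CC(C)C(=O)c1ccc(C)cc1O | intermediate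
5 | (S,S)-2-allyl-1,3-bis(4-bromobenzyl)-2-chlorooctahydro-1H-benzo[d][1,3,2]diazasilole | C=CC[Si]1(Cl)N(Cc2ccc(Br)cc2)[C@H]2CCCC[C@@H]2N1Cc1ccc(Br)cc1 | starting material
6 | (R)-2-(3-hydroxy-2-methylhex-5-en-3-yl)-5-methylphenol | C=CC[C@@](O)(C(C)C)c1ccc(C)cc1O | intermediate
7 | (R)-4-allyl silylene acetal | C=CC[C@@]1(O[Si](C(C)(C)C)(C(C)(C)C)Oc2cc(C)ccc21)C(C)C | intermediate
8 | (R)-methyl ketone | CC(=O)C[C@@]1(O[Si](C(C)(C)C)(C(C)(C)C)Oc2cc(C)ccc21)C(C)C | intermediate
9 | (R)-ethyl ketone | CCC(=O)C[C@@]1(O[Si](C(C)(C)C)(C(C)(C)C)Oc2cc(C)ccc21)C(C)C | intermediate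
10 | α-trifluoroacetyl ketone (C1 epimers/enol) | CC(C(=O)C(F)(F)F)C(=O)C[C@@]1(O[Si](C(C)(C)C)(C(C)(C)C)Oc2cc(C)ccc21)C(C)C | intermediate
11 | (R)-α-methyl-α-diazoketone | CC(=[N+]=[N-])C(=O)C[C@@]1(O[Si](C(C)(C)C)(C(C)(C)C)Oc2cc(C)ccc21)C(C)C | intermediate
12 | norcaradiene (cyclopropane C1–C5–C10, CH3 endo) | O=C1C[C@]2(C(C)C)O[Si](C(C)(C)C)(C(C)(C)C)OC3=CC(C)=C[C@@H]4[C@]1(C)[C@]234 | intermediate
13 | silylene-bridged 2-oxodauca-5,7,9-triene | O=C1C[C@]2(C(C)C)O[Si](C(C)(C)C)(C(C)(C)C)OC3=C2[C@@]1(C)C=CC(C)=C3 | intermediate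
14 | 4β,6-dihydroxydauca-5,7,9-trien-2-one (trienol) | O=C1C[C@@](O)(C(C)C)C2=C(O)C=C(C)C=C[C@@]12C | intermediate
15 | 4β-hydroxydauca-7,9-diene-2,6-dione | O=C1C[C@@](O)(C(C)C)[C@@H]2C(=O)C=C(C)C=C[C@@]12C | intermediate
16 | 4β-hydroxy-10α-(pinacolboryl)dauc-8-ene-2,6-dione | O=C1C[C@@](O)(C(C)C)[C@@H]2C(=O)CC(C)=C[C@@H](B3OC(C)(C)C(C)(C)O3)[C@@]12C | intermediate
17 | 4β,6α-dihydroxy-10α-(pinacolboryl)dauc-8-en-2-one | O=C1C[C@@](O)(C(C)C)[C@@H]2[C@@H](O)CC(C)=C[C@@H](B3OC(C)(C)C(C)(C)O3)[C@@]12C | intermediate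
18 | angelic acid, (Z)-2-methylbut-2-enoic acid | C/C=C(/C)C(=O)O | starting material
19 | angelic 2,4,6-trichlorobenzoic anhydride | C/C=C(/C)C(=O)OC(=O)c1c(Cl)cc(Cl)cc1Cl | intermediate
20 | 6α-angelate of 17 | O=C1C[C@@](O)(C(C)C)[C@@H]2[C@@H](OC(=O)/C(C)=C\C)CC(C)=C[C@@H](B3OC(C)(C)C(C)(C)O3)[C@@]12C | intermediate
21 | 6α-angeloyloxy-4β,10α-dihydroxydauc-8-en-2-one | O=C1C[C@@](O)(C(C)C)[C@@H]2[C@@H](OC(=O)/C(C)=C\C)CC(C)=C[C@@H](O)[C@@]12C | intermediate
22 | benzoic acid | O=C(O)c1ccccc1 | starting material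
23 | 6α-angeloyloxy-10β-benzoyloxy-4β-hydroxydauc-8-en-2-one | O=C1C[C@@](O)(C(C)C)[C@@H]2[C@@H](OC(=O)/C(C)=C\C)CC(C)=C[C@H](OC(=O)c3ccccc3)[C@@]12C | intermediate
24 | 6α-angeloyloxy-10β-benzoyloxydauc-8-ene-2α,4β-diol | O[C@H]1C[C@@](O)(C(C)C)[C@@H]2[C@@H](OC(=O)/C(C)=C\C)CC(C)=C[C@H](OC(=O)c3ccccc3)[C@@]12C | intermediate
25 | CNP0248576.1 | C/C=C(/C)C(=O)O[C@H]1CC(C)=C[C@H](OC(=O)c2ccccc2)[C@@]2(C)[C@@H](OC(C)=O)C[C@@](O)(C(C)C)[C@H]12 | target

## Step count and risks
Total steps: 14. Longest linear sequence: 14 (1 to 25).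

**Step 7 (Buchner reaction).**
- The carbene may instead insert into the isopropyl methine C–H, attack O4 with silyl transfer, or undergo a 1,2-hydride shift to the vinyl ketone.
- The fallback is a carbene-free anionic dearomatisation. It sets out from 9 and returns at 15.
- The TMS enol ether of 9 is brominated with NBS to give the α-bromo ketone F1.
- TBAF strips the silylene. The freed phenoxide closes the five-membered ring by ortho C-alkylation at C5 to give the spirocyclic cyclohexa-2,4-dienone F2.
- DBU then deprotonates C1. Intramolecular 1,6-addition onto C10 followed by 6π ring opening and reprotonation delivers 15.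

**Step 9 (1,6-borylation).**
- Attack at the neopentyl C10 may be slow. The β,γ-enone may drift into conjugation, and the allylboronate may not survive steps 10 and 11.
- The fallback is oxidative. It sets out from 15 and returns at 21.
- mCPBA epoxidises the electron-richer γ,δ-alkene from the α face to give the epoxy enone F3.
- SmI2/MeOH opens F3 reductively to the 10α-hydroxy β,γ-enone F4.
- TESCl/imidazole gives the silyl ether F5, so that the C10 hydroxyl cannot steer hydride to C2.
- Me4NBH(OAc)3 gives the 6α-alcohol F6.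
- Mixed-anhydride angeloylation gives the angelate F7, and HF·pyridine returns to 21.

**Step 12 (Mitsunobu at a neopentyl allylic carbinol).**
- Substitution may stall, or may ionise and give retention.
- The fallback is an oxidation–reduction sequence. It sets out from 21 and returns at 23.
- MnO2 oxidises the allylic alcohol to the enone F8.
- NaBH4/CeCl3·7H2O at −78 °C (Luche) adds hydride from the α face, anti to the axial C1 methyl and faster than at the hindered C2 ketone, to give the 10β-alcohol F9.
- BzCl, DMAP and pyridine give 23.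

## Further compounds
F1 | step 7 | α-bromo ketone (C1 epimers) | CC(Br)C(=O)C[C@@]1(O[Si](C(C)(C)C)(C(C)(C)C)Oc2cc(C)ccc21)C(C)C
F2 | step 7 | spirocyclic cyclohexa-2,4-dienone (C1 epimers) | CC1C(=O)C[C@@](O)(C(C)C)[C@@]12C=CC(C)=CC2=O
F3 | step 9 | 9α,10α-epoxy-4β-hydroxydauc-7-ene-2,6-dione | O=C1C[C@@](O)(C(C)C)[C@@H]2C(=O)C=C(C)[C@H]3O[C@H]3[C@@]12C
F4 | step 9 | 4β,10α-dihydroxydauc-8-ene-2,6-dione | O=C1C[C@@](O)(C(C)C)[C@@H]2C(=O)CC(C)=C[C@@H](O)[C@@]12C
F5 | step 9 | 10α-triethylsilyl ether of F4 | O=C1C[C@@](O)(C(C)C)[C@@H]2C(=O)CC(C)=C[C@@H](O[Si](CC)(CC)CC)[C@@]12C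
F6 | step 9 | 4β,6α-dihydroxy-10α-(triethylsilyloxy)dauc-8-en-2-one | O=C1C[C@@](O)(C(C)C)[C@@H]2[C@@H](O)CC(C)=C[C@@H](O[Si](CC)(CC)CC)[C@@]12C
F7 | step 9 | 6α-angelate of F6 | O=C1C[C@@](O)(C(C)C)[C@@H]2[C@@H](OC(=O)/C(C)=C\C)CC(C)=C[C@@H](O[Si](CC)(CC)CC)[C@@]12C
F8 | step 12 | 6α-angeloyloxy-4β-hydroxydauc-8-ene-2,10-dione | O=C1C[C@@](O)(C(C)C)[C@@H]2[C@@H](OC(=O)/C(C)=C\C)CC(C)=CC(=O)[C@@]12C
F9 | step 12 | 6α-angeloyloxy-4β,10β-dihydroxydauc-8-en-2-one | O=C1C[C@@](O)(C(C)C)[C@@H]2[C@@H](OC(=O)/C(C)=C\C)CC(C)=C[C@H](O)[C@@]12C
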